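The oxane is numbered O1, C2 (arylethyl), C3, C4 (OAc), C5, C6 (aryl). The C4 oxygen is 1,3-related to O1, so O1–C6–C5–C4 is an aldol unit. The plan ties C2 to both oxygens in a temporary 1,3-dioxane: an (S)-β-hydroxy acid (C4–C6) and the arylpropanal (C2) give a dioxanone, whose carbonyl is methylenated to install C3. Me2AlCl then breaks the acetal bond C2–O(C4) and the aluminium enolate closes onto the oxocarbenium ion, forming C2–C3 and the 2,6-cis oxan-4-one in one operation (Petasis–Ferrier rearrangement). This irreversible enolate closure spares the electron-rich benzylic C6–O1 bond. Axial-selective reduction, acetylation and debenzylation follow.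

Key step: step 8

Remark on the chemistry: compounds 1, 3 and 7 are taken as purchasable, and all three phenols are carried as benzyl ethers, which should tolerate every later reagent and leave together in the last step.

Step 1
Reactants: 1 3,4-dihydroxy-5-methoxybenzaldehyde
Product: 2 3,4-bis(benzyloxy)-5-methoxybenzaldehyde
Conditions: BnBr (2.4 equiv), K2CO3, DMF, 60 °C
Reagents that add atoms: benzyl bromide, BrCc1ccccc1
Why: Williamson ether synthesis, in which both phenoxides of 1 are benzylated by SN2 on benzyl bromide under carbonate base that leaves the aldehyde untouched.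

Step 2
Reactants: 2 3,4-bis(benzyloxy)-5-methoxybenzaldehyde; 3 (S)-2-hydroxy-1,2,2-triphenylethyl acetate ((S)-HYTRA)
Product: 5 (S)-2-hydroxy-1,2,2-triphenylethyl (S)-3-[3,4-bis(benzyloxy)-5-methoxyphenyl]-3-hydroxypropanoate, via dilithium enolate 4 (not isolated)
Conditions: 3, LiN(iPr)2 (2.2 equiv), THF, −78 → 0 °C; then 2 in THF/2-methylbutane, −125 °C; aq. NH4Cl; recrystallisation
Reagents that add atoms: none
Why: Auxiliary-controlled acetate aldol addition (HYTRA aldol), in which the doubly deprotonated ester 4 adds to the aldehyde under control of the triphenylglycol backbone; the (S)-auxiliary should give the (S)-carbinol (C6 of the target), because the (R)-reagent gives (R)-3-hydroxy acids of the same priority pattern, and the crystalline adduct should allow the minor diastereomer to be removed.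

Step 3
Reactants: 5 (S)-2-hydroxy-1,2,2-triphenylethyl (S)-3-[3,4-bis(benzyloxy)-5-methoxyphenyl]-3-hydroxypropanoate
Product: 6 (S)-3-[3,4-bis(benzyloxy)-5-methoxyphenyl]-3-hydroxypropanoic acid
Conditions: KOH, MeOH/H2O, 50 °C; then 1 M HCl to pH 3, 0 °C
Reagents that add atoms: potassium hydroxide, [K+].[OH-]
Why: Saponification frees the β-hydroxy acid and the recoverable auxiliary diol without touching the carbinol centre, since a β-hydroxy carboxylate does not readily undergo retro-aldol cleavage, and cold mild acidification avoids benzylic dehydration.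

Step 4
Reactants: 7 4-(3-hydroxypropyl)-2-methoxyphenol (dihydroconiferyl alcohol)
Product: 8 3-[4-(benzyloxy)-3-methoxyphenyl]propan-1-ol
Conditions: BnBr (1.05 equiv), K2CO3, acetone, reflux
Reagents that add atoms: benzyl bromide, BrCc1ccccc1
Why: Chemoselective Williamson etherification, in which only the phenol is deprotonated by K2CO3 so that the primary alcohol stays free.

Step 5
Reactants: 8 3-[4-(benzyloxy)-3-methoxyphenyl]propan-1-ol
Product: 9 3-[4-(benzyloxy)-3-methoxyphenyl]propanal
Conditions: Dess–Martin periodinane, CH2Cl2, 0 °C → rt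
Reagents that add atoms: none
Why: Dess–Martin oxidation should stop at the aldehyde under near-neutral conditions that spare the benzyl ether and the electron-rich arene.

Step 6
Reactants: 6 (S)-3-[3,4-bis(benzyloxy)-5-methoxyphenyl]-3-hydroxypropanoic acid; 9 3-[4-(benzyloxy)-3-methoxyphenyl]propanal
Product: 11 (2R,6S)-6-[3,4-bis(benzyloxy)-5-methoxyphenyl]-2-{2-[4-(benzyloxy)-3-methoxyphenyl]ethyl}-1,3-dioxan-4-one (2,6-cis), via bis-trimethylsilyl derivative 10 (not isolated)
Conditions: 6, (Me3Si)2NH, THF, rt, evaporate; then 9, TMSOTf (10 mol %), CH2Cl2, −78 °C; pyridine quench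
Reagents that add atoms: none
Why: TMSOTf-catalysed silyl acetalisation of the silyl ether/silyl ester pair 10 with the aldehyde closes the temporary 1,3-dioxan-4-one, and the new acetal centre C2 should settle cis to the C6 aryl group because both substituents are then equatorial on the chair.

Step 7
Reactants: 11 (2R,6S)-6-[3,4-bis(benzyloxy)-5-methoxyphenyl]-2-{2-[4-(benzyloxy)-3-methoxyphenyl]ethyl}-1,3-dioxan-4-one
Product: 12 (2R,6S)-6-[3,4-bis(benzyloxy)-5-methoxyphenyl]-2-{2-[4-(benzyloxy)-3-methoxyphenyl]ethyl}-4-methylidene-1,3-dioxane (2,6-cis enol acetal)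
Conditions: Cp2TiMe2 (2.5 equiv), THF/toluene, 65 °C, dark; filtration through basic alumina
Reagents that add atoms: dimethyltitanocene, C[Ti](C)(C1C=CC=C1)C1C=CC=C1
Why: Petasis methylenation, in which Cp2Ti=CH2 formed thermally from Cp2TiMe2 converts the lactone carbonyl into the exocyclic enol ether by a [2+2]/retro-[2+2] sequence under non-acidic conditions that preserve the acetal and both stereocentres.

Step 8
Reactants: 12 (2R,6S)-6-[3,4-bis(benzyloxy)-5-methoxyphenyl]-2-{2-[4-(benzyloxy)-3-methoxyphenyl]ethyl}-4-methylidene-1,3-dioxane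
Product: 14 (2S,6S)-6-[3,4-bis(benzyloxy)-5-methoxyphenyl]-2-{2-[4-(benzyloxy)-3-methoxyphenyl]ethyl}oxan-4-one (2,6-cis), via oxocarbenium aluminium enolate 13 (not isolated)
Conditions: Me2AlCl (2.2 equiv), CH2Cl2, −78 °C; then H2O
Reagents that add atoms: none
Why: Me2AlCl binds the enol-ether oxygen O3 of 12 and cleaves the acetal bond C2–O3, giving the ring-opened zwitterion 13 in which an (E)-oxocarbenium ion O1=C2 and a dimethylchloroaluminium enolate C3=C4–OAl are held together by C5–C6; the enolate carbon C3 then adds to C2 and the oxane forms with C4 as a ketone (Petasis–Ferrier rearrangement, in essence an intramolecular Mukaiyama-aldol-type addition to an oxocarbenium ion and the enolate counterpart of a Prins cyclisation). The oxane closes in a 6-endo-trig mode at the oxocarbenium carbon (6-enolendo with respect to the enolate). The only new stereocentre, C2, is set by the chair transition state in which the C6 aryl group and the C2 arylethyl chain of the (E)-oxocarbenium ion are both pseudo-equatorial, so C6 (from step 2) relays its configuration and the 2,6-cis (2S,6S) ketone should result whatever the acetal configuration of 12. The step needs cleavage of C2–O3 and not of C2–O1, and no ionisation of the electron-rich benzylic C6–O1 bond: the first is secured because only O3 can leave as a stabilised enolate, the second because C–C bond formation by an enolate is fast at −78 °C and irreversible, whereas the alkene nucleophile of a classical Prins closure would leave time for benzylic ionisation and 2-oxonia-Cope exchange. Should a 2-oxonia-Cope shift of 13 nevertheless occur through the same chair, it converges on the same ketone 14.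

Step 9
Reactants: 14 (2S,6S)-6-[3,4-bis(benzyloxy)-5-methoxyphenyl]-2-{2-[4-(benzyloxy)-3-methoxyphenyl]ethyl}oxan-4-one
Product: 16 (2S,4S,6S)-6-[3,4-bis(benzyloxy)-5-methoxyphenyl]-2-{2-[4-(benzyloxy)-3-methoxyphenyl]ethyl}oxan-4-yl acetate (acetate axial), via lithium alkoxide 15 (not isolated)
Conditions: Li[HB(sec-Bu)3] (1.2 equiv), THF, −78 °C; then Ac2O, DMAP (cat.), −78 °C → rt
Reagents that add atoms: acetic anhydride, CC(=O)OC(C)=O
Why: Substrate-controlled ketone reduction with in situ acylation, in which the bulky trialkylborohydride approaches the chair-locked ketone along the equatorial trajectory (the axial one is blocked by the axial hydrogens at C2 and C6) to give the axial (4S) alkoxide 15, which Ac2O traps as the acetate.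

Step 10
Reactants: 16 (2S,4S,6S)-6-[3,4-bis(benzyloxy)-5-methoxyphenyl]-2-{2-[4-(benzyloxy)-3-methoxyphenyl]ethyl}oxan-4-yl acetate
Product: 17 (2S,4S,6S)-6-(3,4-dihydroxy-5-methoxyphenyl)-2-[2-(4-hydroxy-3-methoxyphenyl)ethyl]oxan-4-yl acetate
Conditions: H2 (1 atm), Pd/C (10 wt % Pd), EtOAc, rt
Reagents that add atoms: none
Why: Catalytic hydrogenolysis cleaves the three aryl benzyl ethers under neutral conditions, while the secondary acetate and the cyclic benzylic ether C6–O1, which reacts far more slowly than O-benzyl groups, should survive if the reaction is stopped at full debenzylation.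

Compound list
1 | 3,4-dihydroxy-5-methoxybenzaldehyde (5-hydroxyvanillin) | COc1cc(C=O)cc(O)c1O | starting material
2 | 3,4-bis(benzyloxy)-5-methoxybenzaldehyde | COc1cc(C=O)cc(OCc2ccccc2)c1OCc1ccccc1 | intermediate
3 | (S)-2-hydroxy-1,2,2-triphenylethyl acetate ((S)-HYTRA) | CC(=O)O[C@@H](c1ccccc1)C(O)(c1ccccc1)c1ccccc1 | starting material
4 | dilithium enolate-alkoxide of 3 (doubly deprotonated (S)-HYTRA) | [Li+].[Li+].C=C([O-])O[C@@H](c1ccccc1)C([O-])(c1ccccc1)c1ccccc1 | intermediate
5 | (S)-2-hydroxy-1,2,2-triphenylethyl (S)-3-[3,4-bis(benzyloxy)-5-methoxyphenyl]-3-hydroxypropanoate | COc1cc([C@@H](O)CC(=O)O[C@@H](c2ccccc2)C(O)(c2ccccc2)c2ccccc2)cc(OCc2ccccc2)c1OCc1ccccc1 | intermediate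
6 | (S)-3-[3,4-bis(benzyloxy)-5-methoxyphenyl]-3-hydroxypropanoic acid | COc1cc([C@@H](O)CC(=O)O)cc(OCc2ccccc2)c1OCc1ccccc1 | intermediate
7 | 4-(3-hydroxypropyl)-2-methoxyphenol (dihydroconiferyl alcohol) | COc1cc(CCCO)ccc1O | starting material
8 | 3-[4-(benzyloxy)-3-methoxyphenyl]propan-1-ol | COc1cc(CCCO)ccc1OCc1ccccc1 | intermediate
9 | 3-[4-(benzyloxy)-3-methoxyphenyl]propanal | COc1cc(CCC=O)ccc1OCc1ccccc1 | intermediate
10 | trimethylsilyl (S)-3-[3,4-bis(benzyloxy)-5-methoxyphenyl]-3-(trimethylsilyloxy)propanoate | COc1cc([C@@H](O[Si](C)(C)C)CC(=O)O[Si](C)(C)C)cc(OCc2ccccc2)c1OCc1ccccc1 | intermediate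
11 | (2R,6S)-6-[3,4-bis(benzyloxy)-5-methoxyphenyl]-2-{2-[4-(benzyloxy)-3-methoxyphenyl]ethyl}-1,3-dioxan-4-one (2,6-cis) | COc1cc(CC[C@H]2OC(=O)C[C@@H](c3cc(OCc4ccccc4)c(OCc4ccccc4)c(OC)c3)O2)ccc1OCc1ccccc1 | intermediate
12 | (2R,6S)-6-[3,4-bis(benzyloxy)-5-methoxyphenyl]-2-{2-[4-(benzyloxy)-3-methoxyphenyl]ethyl}-4-methylidene-1,3-dioxane (2,6-cis) | COc1cc(CC[C@H]2OC(=C)C[C@@H](c3cc(OCc4ccccc4)c(OCc4ccccc4)c(OC)c3)O2)ccc1OCc1ccccc1 | intermediate
13 | ring-opened zwitterion: oxocarbenium ion O1=C2 linked through C6–C5 to the dimethylchloroaluminium enolate C3=C4–OAl (C6 S) | COc1cc(CCC=[O+][C@@H](CC(=C)O[Al-](C)(C)Cl)c2cc(OCc3ccccc3)c(OCc3ccccc3)c(OC)c2)ccc1OCc1ccccc1 | intermediate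
14 | (2S,6S)-6-[3,4-bis(benzyloxy)-5-methoxyphenyl]-2-{2-[4-(benzyloxy)-3-methoxyphenyl]ethyl}oxan-4-one (2,6-cis) | COc1cc(CC[C@H]2CC(=O)C[C@@H](c3cc(OCc4ccccc4)c(OCc4ccccc4)c(OC)c3)O2)ccc1OCc1ccccc1 | intermediate
15 | lithium (2S,4S,6S)-6-[3,4-bis(benzyloxy)-5-methoxyphenyl]-2-{2-[4-(benzyloxy)-3-methoxyphenyl]ethyl}oxan-4-olate (axial alkoxide) | [Li+].COc1cc(CC[C@H]2C[C@H]([O-])C[C@@H](c3cc(OCc4ccccc4)c(OCc4ccccc4)c(OC)c3)O2)ccc1OCc1ccccc1 | intermediate
16 | (2S,4S,6S)-6-[3,4-bis(benzyloxy)-5-methoxyphenyl]-2-{2-[4-(benzyloxy)-3-methoxyphenyl]ethyl}oxan-4-yl acetate (2,6-cis, acetate axial) | COc1cc(CC[C@H]2C[C@H](OC(C)=O)C[C@@H](c3cc(OCc4ccccc4)c(OCc4ccccc4)c(OC)c3)O2)ccc1OCc1ccccc1 | intermediate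
17 | (2S,4S,6S)-6-(3,4-dihydroxy-5-methoxyphenyl)-2-[2-(4-hydroxy-3-methoxyphenyl)ethyl]oxan-4-yl acetate | COc1cc(CC[C@H]2C[C@H](OC(C)=O)C[C@@H](c3cc(O)c(O)c(OC)c3)O2)ccc1O | target

Total step count: 10
Longest linear sequence: 8 steps (steps 1, 2, 3, 6, 7, 8, 9, 10)

Steps most likely to fail

1. Step 8 (key rearrangement).
What may go wrong: Lewis-acid ionisation of the electron-rich benzylic C6–O1 bond of 12 or 13, leading to fragmentation or loss of configuration at C6, or opening of the acetal on the wrong side so that no enolate forms.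
The fallback sets out from 2 and comes back at 16. Asymmetric allylboration of 2 with (−)-B-allyldiisopinocampheylborane (Et2O, −78 °C; NaOH, H2O2) should give (S)-1-[3,4-bis(benzyloxy)-5-methoxyphenyl]but-3-en-1-ol F1. Prins cyclisation of F1 with 9 (CF3CO2H, CH2Cl2, 0 °C) closes the same C2–C3 bond by alkene attack on the oxocarbenium ion and should give the all-equatorial (2S,4R,6S)-6-[3,4-bis(benzyloxy)-5-methoxyphenyl]-2-{2-[4-(benzyloxy)-3-methoxyphenyl]ethyl}oxan-4-yl trifluoroacetate F2. K2CO3 in MeOH frees the equatorial (2S,4R,6S)-6-[3,4-bis(benzyloxy)-5-methoxyphenyl]-2-{2-[4-(benzyloxy)-3-methoxyphenyl]ethyl}oxan-4-ol F3. Mitsunobu inversion with AcOH (PPh3, DIAD, THF) then installs the axial acetate, which is 16. The enantiomeric purity would have to be checked at this stage, since 2-oxonia-Cope exchange is the known weakness of alkene Prins closures next to electron-rich arenes.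

2. Step 7 (methylenation).
What may go wrong: incomplete methylenation of the lactone, or hydrolysis and exo-to-endo double-bond migration of the acid-labile enol acetal during isolation.
The fallback sets out from 6 and comes back at 14. Excess MeLi (THF, −78 → 0 °C, cold buffered quench) should convert the acid into (S)-4-[3,4-bis(benzyloxy)-5-methoxyphenyl]-4-hydroxybutan-2-one F4. LiN(iPr)2 (2.2 equiv) and Me3SiCl at −78 °C should give the silyl ether/kinetic terminal silyl enol ether (S)-{1-[3,4-bis(benzyloxy)-5-methoxyphenyl]-3-(trimethylsilyloxy)but-3-en-1-yl}oxy(trimethyl)silane F5. Treatment of F5 with 9 and catalytic TMSOTf (CH2Cl2, −78 °C) is a silyl enol ether Prins cyclisation. It generates the same oxocarbenium ion and closes C2–C3 to give 14 directly, with no titanium reagent and no isolable enol acetal.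

3. Step 2 (acetate aldol).
What may go wrong: insufficient facial selectivity of the enolate addition at very low temperature with an electron-rich, poorly soluble aromatic aldehyde, so that 6 is enriched but not pure.
The fallback sets out from 2 and comes back at 6. Roskamp homologation of 2 with ethyl diazoacetate (NbCl5 cat., CH2Cl2) should give ethyl 3-[3,4-bis(benzyloxy)-5-methoxyphenyl]-3-oxopropanoate F6. Asymmetric transfer hydrogenation with RuCl[(S,S)-TsDPEN](p-cymene) in HCO2H/Et3N should give ethyl (S)-3-[3,4-bis(benzyloxy)-5-methoxyphenyl]-3-hydroxypropanoate F7. LiOH in THF/H2O then returns 6.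

Further compounds
F1 | step 8 | (S)-1-[3,4-bis(benzyloxy)-5-methoxyphenyl]but-3-en-1-ol | COc1cc([C@@H](O)CC=C)cc(OCc2ccccc2)c1OCc1ccccc1
F2 | step 8 | (2S,4R,6S)-6-[3,4-bis(benzyloxy)-5-methoxyphenyl]-2-{2-[4-(benzyloxy)-3-methoxyphenyl]ethyl}oxan-4-yl trifluoroacetate | COc1cc(CC[C@H]2C[C@@H](OC(=O)C(F)(F)F)C[C@@H](c3cc(OCc4ccccc4)c(OCc4ccccc4)c(OC)c3)O2)ccc1OCc1ccccc1
F3 | step 8 | (2S,4R,6S)-6-[3,4-bis(benzyloxy)-5-methoxyphenyl]-2-{2-[4-(benzyloxy)-3-methoxyphenyl]ethyl}oxan-4-ol | COc1cc(CC[C@H]2C[C@@H](O)C[C@@H](c3cc(OCc4ccccc4)c(OCc4ccccc4)c(OC)c3)O2)ccc1OCc1ccccc1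
F4 | step 7 | (S)-4-[3,4-bis(benzyloxy)-5-methoxyphenyl]-4-hydroxybutan-2-one | COc1cc([C@@H](O)CC(C)=O)cc(OCc2ccccc2)c1OCc1ccccc1
F5 | step 7 | (S)-{1-[3,4-bis(benzyloxy)-5-methoxyphenyl]-3-(trimethylsilyloxy)but-3-en-1-yl}oxy(trimethyl)silane | COc1cc([C@@H](O[Si](C)(C)C)CC(=C)O[Si](C)(C)C)cc(OCc2ccccc2)c1OCc1ccccc1
F6 | step 2 | ethyl 3-[3,4-bis(benzyloxy)-5-methoxyphenyl]-3-oxopropanoate | CCOC(=O)CC(=O)c1cc(OC)c(OCc2ccccc2)c(OCc2ccccc2)c1
F7 | step 2 | ethyl (S)-3-[3,4-bis(benzyloxy)-5-methoxyphenyl]-3-hydroxypropanoate | COc1cc([C@@H](O)CC(=O)OCC)cc(OCc2ccccc2)c1OCc1ccccc1
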